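The data were generated by integration for substances that don't exist.

60.0% of the D charged: that is the ceiling on J in these flasks, the charge of X over the charge of D, for each J made takes one X, which at this charge makes X the limiting reagent for J.

| setting | spring | south | south-west | north-west | north-east |
|---|---|---|---|---|---|
| D | 20 mM | 20 mM | 20 mM | 20 mM | 20 mM |
| X | 0.60 equiv | 0.600 equiv | 0.600 equiv | 0.600 equiv | 0.600 equiv |
| G | 6 mM | 6.00 mM | 6.00 mM | 6.00 mM | 6.00 mM |
| L | 3.8 mol% | 2.5 mol% | 2.5 mol% | 2.5 mol% | 2.5 mol% |
| temperature | 15 °C | 15 °C | 55 °C |  | 35 °C |
| remark | run made earlier |  |  | at 15 °C until 8.0 min, from then on at 55 °C |  |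
| time |  | 12 min | 12 min | 12 min | 12 min |

spring run (percent of the D charged)

| time / min | J / % | D / % |
|---|---|---|
| 0.333 | 14.0 | 70.2 |
| 0.667 | 24.6 | 55.0 |
| 1.00 | 32.6 | 43.2 |
| 1.33 | 39.2 | 35.5 |
| 1.50 | 41.8 | 32.9 |
| 2.00 | 46.3 | 26.8 |
| 2.50 | 50.6 | 21.4 |

(standard deviation of a reading: 0.5 percentage points)

- the numbers in the tables scatter with a standard deviation of 0.5 percentage points
- what may be going on: D + X + L -> J + L; D + G -> Z; 2 L -> E; L -> Q
- the earlier runs do not show what temperature does; that part of a forecast is a guess
- no earlier run changes the charge of L; that part of a forecast is a guess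

* the flask with the highest amount of J, in percent of the D charged ("all alike" if they lie within 1.5 percentage points) (south / south-west / north-west / north-east / all alike)
* final J, as a percentage of the D charged, in south
* final J, as a percentage of the D charged, in south-west
* final J, as a percentage of the D charged, in north-west
* final J, as a percentage of the D charged, in north-east

*What do you read from the spring run?* J and D do not add up to the whole. At 2.50 min the gap is 28.0%, close to c(G)/c(D) = 30.0%. So I read the gap as Z, and by this reading nearly all of G has reacted.

*Doesn't that path take D away from J?* It takes D, but X and G together call for 18.0 mM, less than the 20 mM of D charged. When both have finished, 10.0% of D is left over, whichever path runs faster.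

*Then how fast is the ceiling approached?* Work with the fraction of X left, one minus J over the ceiling. In the spring run it is 45.7% at 1.00 min and 15.7% at 2.50 min, which as a decay is a time constant of 1.40 min. Scaled by the loading of L, which is a guess, it becomes 2.13 min. The 12 min of south is then 5.63 time constants, and my reckoning gives 59.8%.

*And if the tail is slower, or heat harms L?* With a time constant of 4.26 min, my reckoning puts south 3.6 percentage points under the ceiling, beyond the margin of 1.5 points. That is my risk, and what heat does is a guess. Still, I commit to "all alike", near the ceiling.

The forecast differs. It named north-west, with 56.5% in south, 46% in south-west, 58% in north-west and 54% in north-east, on the ground that “Heat probably kills the catalyst faster and may shift selectivity”.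

The flasks came out all alike: 59.0% in south, 59.6% in south-west, 59.5% in north-west and 59.5% in north-east, with south 1.00 point under the ceiling of 60.0%.

    D + X + L → J + L, rate k1*[D]*[X]*[L]/(1 + ([D]/sat1)) (1.87 mM, k = 17400 M⁻² s⁻¹, Ea = 16.0 kJ mol⁻¹)
    D + G → Z (k = 529 M⁻¹ min⁻¹, Ea = 56.0 kJ mol⁻¹)
    2 L → E (k = 107 M⁻¹ min⁻¹, Ea = 35.0 kJ mol⁻¹)
    L → Q (k = 3.05 × 10⁻⁴ min⁻¹, Ea = 100 kJ mol⁻¹)
    (constants at 35 °C)

In north-west the path to Z had done half its turnover up to 12.0 min by 0.349 min and the path to J by 1.28 min. X stood at 4.43% of its charge at the change of temperature, 8.00 min, and at 0.775% at 12.0 min, with D at 10.5%. A neighbour of north-west charged with 0.150 equiv of X has a ceiling of 15.0% and a left-over D of 55.0%, and it ended with J at 15.0% and D at 55.0%.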